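## Retrosynthetic overview
1. The target 2-acylglycerol is cut at the ester C–O bond. This gives halim-1(10)-en-15-oic acid and glycerol protected as its 1,3-benzylidene acetal, which is removed last.
2. The bicyclic acid comes from an acyclic (3R,6Z,10E)-trienoic acid in one acid-catalysed cascade. Ring A closes first (C4–C5), ring B second (C9–C10). A 1,2-H shift C9→C8, the key 1,2-methyl shift C10→C9 and loss of H-1 follow.
3. The trienoic acid is cut at C3–C4 into (3Z,7E)-homofarnesyl Grignard and (R)-β-butyrolactone, which is the source of C13.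
4. The 6Z alkene comes from homogeranylcopper, propyne and oxirane. The 10E alkene comes from a 4-methylpent-3-enyl cuprate, lithiated 2,3-dihydrofuran and MeI.

Assumption: with halimane numbering the SMILES reads 5S,8R,9R,13R (H-5, the C8 methyl and the side chain on one face, the C9 methyl on the other), and the (S,S) acid of step 6 is taken to give the 5S series; its mirror image is used if the sense proves opposite.

## Route

Step 1
Reactants: 1 5-bromo-2-methylpent-2-ene; 2 2,3-dihydrofuran
Product: 7 homogeraniol [(3E)-4,8-dimethylnona-3,7-dien-1-ol], via 4-methylpent-3-enyllithium 3 (not isolated), via 5-lithio-2,3-dihydrofuran 4 (not isolated), via lithium alkyl(dihydrofuranyl)cuprate 5 (not isolated), via Z-alkenylcopper lithium alkoxide 6 (not isolated)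
Conditions: 1, Li (2 equiv), Et2O, −15 °C; 2, t-BuLi, THF, −78 → 0 °C; CuBr·SMe2 (1 equiv), Et2O/Me2S, −78 → 20 °C; MeI, DMPU, 0 → 20 °C; aq NH4Cl
Reagents that add atoms: iodomethane, CI
Why: Kocienski 1,2-metallate rearrangement: in cuprate 5 the alkyl group migrates from copper to the oxygen-bearing alkenyl carbon with inversion and loss of the ring alkoxide, so copper in 6 ends cis to the CH2CH2OLi arm and methylation with retention gives only the E trisubstituted alkene.

Step 2
Reactants: 7 homogeraniol
Product: 8 homogeranyl bromide [(6E)-9-bromo-2,6-dimethylnona-2,6-diene]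
Conditions: CBr4, PPh3, CH2Cl2, 0 °C
Reagents that add atoms: tetrabromomethane, BrC(Br)(Br)Br
Why: Appel reaction, an SN2 displacement of the primary alkoxyphosphonium ion by bromide under neutral conditions that leaves both alkenes and their geometry untouched.

Step 3
Reactants: 8 homogeranyl bromide; 9 propyne; 10 oxirane
Product: 13 (3Z,7E)-homofarnesol [(3Z,7E)-4,8,12-trimethyltrideca-3,7,11-trien-1-ol], via homogeranylmagnesium bromide 11 (not isolated), via Z-alkenylcopper 12 (not isolated)
Conditions: Mg, Et2O; CuBr·SMe2 (1 equiv), Et2O/Me2S, −45 °C; 9, −25 °C, 48 h; PhC≡CLi (1 equiv), DMPU, −78 °C; 10, −78 → 0 °C; aq NH4Cl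
Reagents that add atoms: none
Why: Normant carbocupration: the alkylcopper made from 11 adds syn to propyne with the chain going to the internal carbon and copper to the terminal one, so chain and copper are cis in 12, and after activation by the non-transferable phenylacetylide ligand the alkenyl group opens oxirane with retention, which fixes the 3Z alkene.

Step 4
Reactants: 13 (3Z,7E)-homofarnesol
Product: 14 (3Z,7E)-homofarnesyl bromide [(3Z,7E)-1-bromo-4,8,12-trimethyltrideca-3,7,11-triene]
Conditions: CBr4, PPh3, CH2Cl2, 0 °C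
Reagents that add atoms: tetrabromomethane, BrC(Br)(Br)Br
Why: Appel reaction as in step 2, neutral and without allylic positions at risk, so the Z and E alkenes are kept.

Step 5
Reactants: 14 (3Z,7E)-homofarnesyl bromide; 15 (R)-β-butyrolactone [(4R)-4-methyloxetan-2-one]
Product: 17 (3R,6Z,10E)-3,7,11,15-tetramethylhexadeca-6,10,14-trienoic acid, via (3Z,7E)-homofarnesylmagnesium bromide 16 (not isolated)
Conditions: Mg, THF, 20 °C; 15, CuBr·SMe2 (10 mol %), THF/Me2S, −30 → 0 °C; 1 M HCl
Reagents that add atoms: none
Why: Copper-catalysed SN2 opening of a β-lactone by a Grignard reagent at the alkyl C–O carbon instead of the acyl carbon, with clean inversion, so (R)-15 gives the 3R centre (C13 of the target; the descriptor stays R because the priority order changes), as known for 3-methylalkanoic acids such as citronellic acid.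

Step 6
Reactants: 17 (3R,6Z,10E)-trienoic acid
Product: 21 (5S,8R,9R,13R)-halim-1(10)-en-15-oic acid, via 9-epi-labdan-8-yl cation 18 (not isolated), via 8β-H-labdan-9-yl cation 19 (not isolated), via haliman-10-yl cation 20 (not isolated)
Conditions: (S,S)-imidodiphosphorimidate Brønsted acid (IDPi, 5 mol %; two (S)-BINOL phosphorus units, 3,3'-spiro[cyclohexane-1,9'-fluoren]-2'-yl walls, N-SO2C6F5 groups), (CF3)3COH/CH2Cl2 1:1, 0.02 M, −40 °C, 72 h; Et3N; AgNO3–SiO2 chromatography
Reagents that add atoms: none
Why: Proposed new method: the confined chiral acid protonates only the slim terminal isopropylidene alkene of 17 held chair–chair in its pocket, so ring A and then ring B close under Stork–Eschenmoser control (10E gives the trans fusion and 5S, 6Z puts the side chain axial and H-9 on the face of the C10 methyl, cation 18); the weakly basic anion and the non-nucleophilic fluoroalcohol leave the tertiary cation time to relax ring B to a twist form that relieves the axial chain and aligns C9–H, a suprafacial 1,2-H shift C9→C8 gives 19 (sets 8R), and the axial C10 methyl then migrates to C9 on the same face through the discrete cation to give 20 (sets quaternary 9R); the charge is then back at C10 beside the C1–C3 rim where the anion stayed after delivering its proton to C3, so the anion removes the exposed axial H-1 and not the H-5 shielded by the gem-dimethyl group, and the bulky bicyclic alkene cannot re-enter the pocket to be isomerised; the closest known reaction types are the IDPi-catalysed asymmetric polyene cyclisation ended by a hydroxyl group, catalytic asymmetric Wagner–Meerwein shifts of purely aliphatic cations, and the BF3-induced H/methyl shift cascade from drimanes to friedodrimanes, while the new elements are the union of cyclisation and skeletal shift in one catalytic event, the ending by regioselective proton loss and the use of a 6Z polyene.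

Step 7
Reactants: 21 halim-1(10)-en-15-oic acid; 22 cis-2-phenyl-1,3-dioxan-5-ol (glycerol protected as its 1,3-benzylidene acetal)
Product: 23 cis-2-phenyl-1,3-dioxan-5-yl (5S,8R,9R,13R)-halim-1(10)-en-15-oate
Conditions: i-PrN=C=Ni-Pr (DIC), 4-(dimethylamino)pyridine (10 mol %), CH2Cl2, 0 → 20 °C
Reagents that add atoms: none
Why: Steglich esterification of an unhindered CH2CO2H group with the only free hydroxyl of 22 under neutral conditions that leave the 1(10)-alkene and all four stereocentres untouched.

Step 8
Reactants: 23 benzylidene-protected ester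
Product: 24 1,3-dihydroxypropan-2-yl (5S,8R,9R,13R)-halim-1(10)-en-15-oate (target)
Conditions: B(OH)3, B(OEt)3, 100 °C, 20 min, evaporate; Et2O/H2O, 0 °C; B(OH)3-impregnated SiO2
Reagents that add atoms: none
Why: Boric acid-mediated cleavage of the benzylidene acetal, the standard entry to 2-monoacylglycerols: the freed 1,3-diol is held as a borate until cold aqueous release, which suppresses 2→1 acyl migration, and the weak acid does not protonate the trisubstituted alkene.

## Compound list
1 | 5-bromo-2-methylpent-2-ene | CC(C)=CCCBr | starting material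
2 | 2,3-dihydrofuran | C1CC=CO1 | starting material
3 | 4-methylpent-3-enyllithium | [Li]CCC=C(C)C | intermediate
4 | 5-lithio-2,3-dihydrofuran | [Li]C1=CCCO1 | intermediate
5 | lithium (4,5-dihydrofuran-2-yl)(4-methylpent-3-enyl)cuprate | [Li+].CC(C)=CCC[Cu-]C1=CCCO1 | intermediate
6 | lithium (3Z)-4-cuprio-8-methylnona-3,7-dien-1-olate (Cu cis to the CH2CH2OLi arm) | [Li]OCC/C=C(\[Cu])CCC=C(C)C | intermediate
7 | homogeraniol, (3E)-4,8-dimethylnona-3,7-dien-1-ol | CC(C)=CCC/C(C)=C/CCO | intermediate
8 | homogeranyl bromide, (6E)-9-bromo-2,6-dimethylnona-2,6-diene | CC(C)=CCC/C(C)=C/CCBr | intermediate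
9 | propyne | CC#C | starting material
10 | oxirane | C1CO1 | starting material
11 | homogeranylmagnesium bromide | CC(C)=CCC/C(C)=C/CC[Mg]Br | intermediate
12 | (1Z,5E)-2,6,10-trimethylundeca-1,5,9-trien-1-ylcopper | CC(C)=CCC/C(C)=C/CC/C(C)=C\[Cu] | intermediate
13 | (3Z,7E)-homofarnesol, (3Z,7E)-4,8,12-trimethyltrideca-3,7,11-trien-1-ol | CC(C)=CCC/C(C)=C/CC/C(C)=C\CCO | intermediate
14 | (3Z,7E)-1-bromo-4,8,12-trimethyltrideca-3,7,11-triene | CC(C)=CCC/C(C)=C/CC/C(C)=C\CCBr | intermediate
15 | (R)-β-butyrolactone, (4R)-4-methyloxetan-2-one | C[C@@H]1CC(=O)O1 | starting material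
16 | (3Z,7E)-homofarnesylmagnesium bromide | CC(C)=CCC/C(C)=C/CC/C(C)=C\CC[Mg]Br | intermediate
17 | (3R,6Z,10E)-3,7,11,15-tetramethylhexadeca-6,10,14-trienoic acid | C[C@H](CC/C=C(/C)CC/C=C(\C)CCC=C(C)C)CC(=O)O | intermediate
18 | 9-epi-labdan-8-yl cation (5α-H, 9β-H, 10β-Me, 13R, free CO2H) | C[C@H](CC[C@@H]1[C+](C)CC[C@H]2C(C)(C)CCC[C@]12C)CC(=O)O | intermediate
19 | labdan-9-yl cation (5α-H, 8β-H, 8α-Me, 10β-Me, 13R) | C[C@H](CC[C+]1[C@H](C)CC[C@H]2C(C)(C)CCC[C@]12C)CC(=O)O | intermediate
20 | haliman-10-yl cation (5α-H, 8α-Me, 9β-Me, 13R) | C[C@H](CC[C@@]1(C)[C+]2CCCC(C)(C)[C@@H]2CC[C@H]1C)CC(=O)O | intermediate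
21 | (5S,8R,9R,13R)-halim-1(10)-en-15-oic acid, (3R)-3-methyl-5-[(1R,2R,4aS)-1,2,5,5-tetramethyl-1,2,3,4,4a,5,6,7-octahydronaphthalen-1-yl]pentanoic acid | C[C@H](CC[C@@]1(C)C2=CCCC(C)(C)[C@@H]2CC[C@H]1C)CC(=O)O | intermediate
22 | cis-2-phenyl-1,3-dioxan-5-ol (1,3-O-benzylideneglycerol) | O[C@H]1CO[C@@H](c2ccccc2)OC1 | starting material
23 | cis-2-phenyl-1,3-dioxan-5-yl (5S,8R,9R,13R)-halim-1(10)-en-15-oate | C[C@H](CC[C@@]1(C)C2=CCCC(C)(C)[C@@H]2CC[C@H]1C)CC(=O)O[C@H]1CO[C@@H](c2ccccc2)OC1 | intermediate
24 | 1,3-dihydroxypropan-2-yl (5S,8R,9R,13R)-halim-1(10)-en-15-oate | C[C@H](CC[C@@]1(C)C2=CCCC(C)(C)[C@@H]2CC[C@H]1C)CC(=O)OC(CO)CO | target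

## Step count and risks
Total step count: 8. Longest linear sequence: 8 (steps 1 to 8).

**Step 6 (the new cascade).** Four failures are possible.
- The cascade may stop at labdenes.
- It may leak through the 8(9)-alkene to the C8 epimer.
- It may end in the tetrasubstituted alkene.
- A cation may be trapped by the carboxyl group.

The fallback uses known chemistry, sets out from 17 and comes back at 21. Cyclisation and shift are done as two separate, stoichiometric operations. First, 17 is cyclised with the chiral Lewis-acid-assisted Brønsted acid (R)-2-[(2-fluorobenzyl)oxy]-2'-hydroxy-1,1'-binaphthyl·SnCl4 (2 equiv, toluene, −78 °C). This gives isolated 9-epi-labd-7-en-15-oic acid F1 together with 9-epi-labd-8(17)-en-15-oic acid F2. The pair is then re-ionised at C8 with BF3·OEt2 (CH2Cl2, −50 → −5 °C), the classical Wagner–Meerwein H/methyl shift. Finally 21 is separated from regioisomeric alkenes on AgNO3-impregnated silica.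

**Step 3 (carbocupration and oxirane opening).** The addition to propyne is slow, the organocopper is thermally fragile and the alkenylcopper is sluggish towards oxirane. The fallback sets out from 8 and comes back at 13. Dilithiated but-3-yn-1-ol (n-BuLi 2 equiv, THF/DMPU) is alkylated with 8 to give (7E)-8,12-dimethyltrideca-7,11-dien-3-yn-1-ol F3. An alkoxide-directed syn methylmagnesiation (MeMgBr, Fe(acac)3 10 mol %, THF, 0 °C) followed by protonation places the methyl on the distal alkyne carbon. This leaves both chains cis, that is the 3Z alkene of 13.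

**Step 8 (acetal cleavage).** Acyl migration from O-2 to O-1 may occur during heating or chromatography. The fallback sets out from 21 and comes back at 24, and it avoids acetals and heat altogether. Glycerol is silylated (i-Pr3SiCl 2 equiv, imidazole, DMF) to give 1,3-bis(triisopropylsilyloxy)propan-2-ol F4. This is esterified with 21 (DIC, 4-(dimethylamino)pyridine) to give the bis-silyl ester F5. The silyl ethers are then cleaved with Bu4NF/AcOH (1:1) in THF at 0 °C.

## Further compounds
F1 | step 6 | 9-epi-labd-7-en-15-oic acid (5α-H, 9β-H, 10β-Me, 13R) | C[C@H](CC[C@@H]1C(C)=CC[C@H]2C(C)(C)CCC[C@]12C)CC(=O)O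
F2 | step 6 | 9-epi-labd-8(17)-en-15-oic acid (5α-H, 9β-H, 10β-Me, 13R) | C[C@H](CC[C@@H]1C(=C)CC[C@H]2C(C)(C)CCC[C@]12C)CC(=O)O
F3 | step 3 | (7E)-8,12-dimethyltrideca-7,11-dien-3-yn-1-ol | CC(C)=CCC/C(C)=C/CCC#CCCO
F4 | step 8 | 1,3-bis(triisopropylsilyloxy)propan-2-ol | OC(CO[Si](C(C)C)(C(C)C)C(C)C)CO[Si](C(C)C)(C(C)C)C(C)C
F5 | step 8 | 1,3-bis(triisopropylsilyloxy)propan-2-yl (5S,8R,9R,13R)-halim-1(10)-en-15-oate | C[C@H](CC[C@@]1(C)C2=CCCC(C)(C)[C@@H]2CC[C@H]1C)CC(=O)OC(CO[Si](C(C)C)(C(C)C)C(C)C)CO[Si](C(C)C)(C(C)C)C(C)C
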